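Ring A is disconnected across C1–C2 and C5–C6, so that one (4+2) cycloaddition with loss of CO2 builds the whole ring. The key step exploits two features of ring A: the adjacent oxygen-bearing carbons C1 and C6, and the meta pattern C3–Br/C4–H/C5–Br. The bromine pattern is carried in by 3,5-dibromo-2H-pyran-2-one. The C1–C6 edge comes from an alkyne that already holds the ether oxygen to ring B on one carbon and boron, a masked hydroxyl, on the other. The precursor is therefore the pinacol boronate of (2-bromophenoxy)acetylene, and no catechol has to be etherified selectively. Oxidation of C–B and ortho-bromination at C2 finish the route.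

Key step: step 4

Numbering used: ring A is the phenol ring, C1 (OH), C2 (Br), C3 (Br), C4 (H), C5 (Br), C6 (O to ring B); ring B is the 2-bromophenyl ring. Pyranone C3, C4, C5 and C6 become ring A C5, C4, C3 and C2; the alkyne carbons become C6 (O) and C1 (B).

Remark on the chemistry: the target has no stereocentre. The only stereo-elements on the way are the Z double bond of 6 and the two bridgehead centres of the transient, racemic lactone 12, which vanish on aromatisation.

Step 1
Reactants: 1 coumalic acid
Product: 2 3,5-dibromo-2H-pyran-2-one
Conditions: NBS (2.5 equiv), LiOAc, MeCN–H2O, rt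
Reagents that add atoms: N-bromosuccinimide, O=C1CCC(=O)N1Br
Why: Bromodecarboxylation at C5 (Hunsdiecker-type ipso-substitution of the carboxylate) and electrophilic bromination at the enolic C3 of the pyranone both proceed with NBS in one pot, a known transformation of coumalic acid.

Step 2
Reactants: 3 2-bromophenol; 4 (Z)-1,2-dichloroethene
Product: 6 1-bromo-2-{[(Z)-2-chloroethenyl]oxy}benzene, via chloroethyne 5 (not isolated)
Conditions: 4 (3 equiv), KOH (powdered, 1.5 equiv), DMSO, 50 °C, N2, closed vessel
Reagents that add atoms: none
Why: KOH in DMSO removes HCl from 4 by anti elimination to give chloroethyne, to which the phenoxide adds trans at the unsubstituted carbon (elimination–addition, nucleophilic vinylation), so the Z-2-chlorovinyl ether forms with the aryl bromide untouched, and excess 4 suppresses a second addition.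

Step 3
Reactants: 6 1-bromo-2-{[(Z)-2-chloroethenyl]oxy}benzene; 7 2-isopropoxy-4,4,5,5-tetramethyl-1,3,2-dioxaborolane
Product: 11 2-[(2-bromophenoxy)ethynyl]-4,4,5,5-tetramethyl-1,3,2-dioxaborolane, via 1-bromo-2-(ethynyloxy)benzene 8 (not isolated), via lithium (2-bromophenoxy)ethynide 9 (not isolated), via lithium alkynyl(isopropoxy)borate 10 (not isolated)
Conditions: LiN(iPr)2 (2.2 equiv), THF, −78 → −30 °C; 7, −78 °C; HCl in Et2O (enough to neutralise all base), −78 °C → rt; filter under N2
Reagents that add atoms: none
Why: In the Z ether the hydrogen on the oxygen-bearing carbon is anti to chlorine, so the amide base removes HCl by E2 and a second equivalent deprotonates the terminal ynol ether (Arens-type alkoxyacetylide synthesis) without any bromine–lithium exchange at ring B, after which electrophilic borylation with 7 and protonolysis of the borate release the alkynylboronate as in the standard synthesis of alkynyl pinacol boronates.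

Step 4
Reactants: 2 3,5-dibromo-2H-pyran-2-one; 11 2-[(2-bromophenoxy)ethynyl]-4,4,5,5-tetramethyl-1,3,2-dioxaborolane
Product: 13 2-[3,5-dibromo-2-(2-bromophenoxy)phenyl]-4,4,5,5-tetramethyl-1,3,2-dioxaborolane, via bridged dienyl lactone 12 (not isolated)
Conditions: 11 (1.5 equiv), PhMe, 110 °C, sealed tube, BHT (cat.), Ar
Reagents that add atoms: none
Why: The ambiphilic dibromopyranone 2 engages the push–pull alkyne 11 in a concerted, asynchronous (4+2) cycloaddition across C3 and C6 of the pyranone (Diels–Alder reaction), and the bridged dienyl lactone 12 then expels CO2 by retro-(4+2) cycloreversion, which makes the sequence irreversible and aromatises ring A. The closest known reaction type is the benzannulation of 2-pyranones, 3,5-dibromo-2-pyranone among them, with alkynylboronates to give aryl boronates; what is new is only the aryloxy substituent on the alkyne. Ring A, the only ring formed, is closed by an intermolecular (4+2) cycloaddition that makes C1–C2 and C5–C6 at once, the other four ring atoms (C2 to C5) being the diene carbons of 2. No stereocentre survives, since the two bridgehead centres of racemic 12 become sp2 on loss of CO2. The step needs regiocontrol, and the alkyne supplies it: donation from the oxygen lone pair and withdrawal by the empty boron p orbital polarise the triple bond so that the boron-bearing carbon is the nucleophilic end, which bonds to C6, the most electrophilic terminus of the diene and the position where enol ethers attack 3-bromo- and 3,5-dibromopyranones, leaving OAr next to the C3-derived bromine (C5 of ring A) and boron next to the C6-derived CH (C2 of ring A). A modest excess of 11, exclusion of moisture and a radical inhibitor guard against loss of the thermally sensitive alkyne.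

Step 5
Reactants: 13 2-[3,5-dibromo-2-(2-bromophenoxy)phenyl]-4,4,5,5-tetramethyl-1,3,2-dioxaborolane
Product: 14 3,5-dibromo-2-(2-bromophenoxy)phenol
Conditions: KHSO5 (as Oxone, 1.1 equiv), acetone–H2O, rt
Reagents that add atoms: potassium peroxymonosulfate, [K+].[O-]S(=O)(=O)OO
Why: ipso-Oxidation of the aryl boronate, in which the peroxide adds to boron, the aryl group migrates from boron to oxygen at the same carbon and the borate ester is hydrolysed to the phenol, while the aryl bromides and the diaryl ether are inert.

Step 6
Reactants: 14 3,5-dibromo-2-(2-bromophenoxy)phenol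
Product: 15 2,3,5-tribromo-6-(2-bromophenoxy)phenol
Conditions: NBS (1.05 equiv), iPr2NH (10 mol%), CH2Cl2, 0 °C → rt
Reagents that add atoms: N-bromosuccinimide, O=C1CCC(=O)N1Br
Why: Amine-mediated ortho-bromination of a phenol (electrophilic aromatic substitution), in which the N-bromoamine formed from NBS and iPr2NH delivers bromine through a hydrogen-bonded phenol complex to C2, the only free ortho position, whereas para C4 is flanked by two bromines and ring B is a far less activated aryl ether.

Compound list
1 | coumalic acid (2-oxo-2H-pyran-5-carboxylic acid) | O=C(O)C1=COC(=O)C=C1 | starting material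
2 | 3,5-dibromo-2H-pyran-2-one | O=C1OC=C(Br)C=C1Br | intermediate
3 | 2-bromophenol | Oc1ccccc1Br | starting material
4 | (Z)-1,2-dichloroethene | Cl/C=C\Cl | starting material
5 | chloroethyne | ClC#C | intermediate (not isolated)
6 | 1-bromo-2-{[(Z)-2-chloroethenyl]oxy}benzene | Cl/C=C\Oc1ccccc1Br | intermediate
7 | 2-isopropoxy-4,4,5,5-tetramethyl-1,3,2-dioxaborolane | CC(C)OB1OC(C)(C)C(C)(C)O1 | starting material
8 | 1-bromo-2-(ethynyloxy)benzene | C#COc1ccccc1Br | intermediate (not isolated)
9 | lithium (2-bromophenoxy)ethynide | [Li+].[C-]#COc1ccccc1Br | intermediate (not isolated)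
10 | lithium [(2-bromophenoxy)ethynyl](isopropoxy)(pinacolato)borate | [Li+].CC(C)O[B-]1(C#COc2ccccc2Br)OC(C)(C)C(C)(C)O1 | intermediate (not isolated)
11 | 2-[(2-bromophenoxy)ethynyl]-4,4,5,5-tetramethyl-1,3,2-dioxaborolane | CC1(C)OB(OC1(C)C)C#COc1ccccc1Br | intermediate
12 | 4,7-dibromo-5-(2-bromophenoxy)-6-(4,4,5,5-tetramethyl-1,3,2-dioxaborolan-2-yl)-2-oxabicyclo[2.2.2]octa-5,7-dien-3-one, racemic | O=C1OC2C(B3OC(C)(C)C(C)(C)O3)=C(Oc3ccccc3Br)C1(Br)C=C2Br | intermediate (not isolated)
13 | 2-[3,5-dibromo-2-(2-bromophenoxy)phenyl]-4,4,5,5-tetramethyl-1,3,2-dioxaborolane | CC1(C)OB(OC1(C)C)c1cc(Br)cc(Br)c1Oc1ccccc1Br | intermediate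
14 | 3,5-dibromo-2-(2-bromophenoxy)phenol | Oc1cc(Br)cc(Br)c1Oc1ccccc1Br | intermediate
15 | 2,3,5-tribromo-6-(2-bromophenoxy)phenol | Oc1c(Br)c(Br)cc(Br)c1Oc1ccccc1Br | target

Total step count: 6. Longest linear sequence: 5 (steps 2 to 6, from 2-bromophenol).

Steps most likely to fail

The cycloaddition of step 4 is the riskiest. The ynol ether boronate may polymerise or hydrolyse before it adds, or the two orientations of the alkyne may compete and erode regiocontrol. The fallback gives up the benzannulation and uses a preformed arene; it sets out from 3 and returns at 14. Nucleophilic aromatic substitution of 3 on 3,5-dibromo-2-fluorobenzaldehyde F1 (K2CO3, DMAc, 100 °C), whose fluorine is activated by the ortho formyl group, should give 3,5-dibromo-2-(2-bromophenoxy)benzaldehyde F2. Baeyer–Villiger oxidation with mCPBA in CH2Cl2, with migration of the oxygen-substituted aryl group, should give 3,5-dibromo-2-(2-bromophenoxy)phenyl formate F3. Hydrolysis with KOH in MeOH–H2O and acidification would deliver 14.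

Step 3 is next. Deprotonation at the chlorine-bearing carbon of 6 could expel aryloxide instead of chloride, fragmenting the ether back to phenoxide and chloroethyne. Over-reaction in step 2 would likewise starve this step of material. The fallback is the dichlorovinyl ether route, in which loss of chloride is the established course; it sets out from 3 and rejoins at 9. Phenol 3 and trichloroethene F4 (K2CO3, DMF, 70 °C) should give, through dichloroethyne F5, 1-bromo-2-{[(E)-1,2-dichloroethenyl]oxy}benzene F6. n-BuLi (2.0 equiv, Et2O, −78 °C) would deprotonate F6 and eliminate LiCl to give 1-bromo-2-[(chloroethynyl)oxy]benzene F7. Chlorine–lithium exchange with the second equivalent then gives 9, which is borylated with 7 and released with HCl as in step 3 to reach 11. The cold ethereal solvent and the exact stoichiometry are chosen because bromine–lithium exchange at ring B is slow under these conditions.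

Step 6 is third. Bromine may enter at C4, para to the hydroxyl, or a second bromination may follow. The fallback replaces electrophilic substitution by directed metalation; it sets out from 14 and returns at 15. Carbamoylation (Et2NCOCl, K2CO3, MeCN, 80 °C) should give 3,5-dibromo-2-(2-bromophenoxy)phenyl diethylcarbamate F8. Magnesiation with (2,2,6,6-tetramethylpiperidin-1-yl)MgCl·LiCl (THF, −20 → 0 °C), which tolerates aryl bromides, should occur at C2 because the carbamate both coordinates the base and, with the C3 bromine, acidifies that position, giving the arylmagnesium chloride F9. Quenching with BrCl2C–CCl2Br would give 2,3,5-tribromo-6-(2-bromophenoxy)phenyl diethylcarbamate F10. Hydrolysis (KOH, EtOH–H2O, reflux) and acidification would release 15.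

Further compounds
F1 | step 4 | 3,5-dibromo-2-fluorobenzaldehyde | O=Cc1cc(Br)cc(Br)c1F
F2 | step 4 | 3,5-dibromo-2-(2-bromophenoxy)benzaldehyde | O=Cc1cc(Br)cc(Br)c1Oc1ccccc1Br
F3 | step 4 | 3,5-dibromo-2-(2-bromophenoxy)phenyl formate | O=COc1cc(Br)cc(Br)c1Oc1ccccc1Br
F4 | step 3 | trichloroethene | ClC=C(Cl)Cl
F5 | step 3 | dichloroethyne | ClC#CCl
F6 | step 3 | 1-bromo-2-{[(E)-1,2-dichloroethenyl]oxy}benzene | Cl/C=C(/Cl)Oc1ccccc1Br
F7 | step 3 | 1-bromo-2-[(chloroethynyl)oxy]benzene | ClC#COc1ccccc1Br
F8 | step 6 | 3,5-dibromo-2-(2-bromophenoxy)phenyl diethylcarbamate | CCN(CC)C(=O)Oc1cc(Br)cc(Br)c1Oc1ccccc1Br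
F9 | step 6 | [3,4-dibromo-2-(diethylcarbamoyloxy)-3'... ring A C2-magnesiated carbamate] 2-(diethylcarbamoyloxy)-4,6-dibromo-3-(2-bromophenoxy)... arylmagnesium chloride–lithium chloride complex of F8 metalated at ring A C2 | CCN(CC)C(=O)Oc1c([Mg]Cl)c(Br)cc(Br)c1Oc1ccccc1Br.[Li+].[Cl-]
F10 | step 6 | 2,3,5-tribromo-6-(2-bromophenoxy)phenyl diethylcarbamate | CCN(CC)C(=O)Oc1c(Br)c(Br)cc(Br)c1Oc1ccccc1Br
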